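**Retrosynthetic overview**
- Schisandrone ⇐ its 7‑O‑benzyl ether (final hydrogenolysis under neutral conditions).
- The cyclohexanone ring (C1, C2, C3, C4, C4a, C8a) is not closed as a six‑membered ring. It comes from a 1‑aryl‑cyclobutanol whose ring holds C1–C4 with an extra C1–C4 bond; oxidative scission of that bond and closure C4→C4a insert the arene carbons C8a/C4a (4 → 6).
- Enabling feature: C1 is an aryl‑ketone carbon and C4 a diaryl‑substituted methine, 1,4‑related across the cis‑dimethyl unit C2/C3. In the cyclobutanol their bond is strained, carries the carbinol oxygen and is benzylic to the dimethoxyphenyl ring; C4a lies ortho to C8a and para to O7.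
- Cyclobutanol ⇐ 3‑(benzyloxy)‑4‑methoxyphenyl metal + cis‑3,4‑dimethyl‑2‑arylcyclobutanone ⇐ homoveratric amide of a C2‑symmetric pyrrolidine + cis‑2‑butene (keteniminium [2+2]).
- Ring order: cyclobutane (step 2), then the tetralone carbocycle by expansion (step 5); both arenes are bought. C2/C3 come from olefin geometry plus auxiliary, C4 from the key step.

Key step: step 5

Assumption: on a steric model the (2R,5R)‑auxiliary should give the (3R,4S)‑cyclobutanone; if the first run shows the opposite sense, the commercial (2S,5S)‑amine is used and nothing else changes.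

**Step 1**
Reactants: 1 (3,4‑dimethoxyphenyl)acetyl chloride; 2 (2R,5R)‑2,5‑dimethylpyrrolidine
Product: 3 2‑(3,4‑dimethoxyphenyl)‑1‑[(2R,5R)‑2,5‑dimethylpyrrolidin‑1‑yl]ethan‑1‑one
Conditions: Et3N, CH2Cl2, 0 °C → rt
Reagents that add atoms: none
Why: N‑acylation of a secondary amine by an acid chloride (Schotten–Baumann type); no stereocentre is formed or touched.

**Step 2**
Reactants: 3 2‑(3,4‑dimethoxyphenyl)‑1‑[(2R,5R)‑2,5‑dimethylpyrrolidin‑1‑yl]ethan‑1‑one; 4 (Z)‑but‑2‑ene
Product: 7 (3R,4S)‑2‑(3,4‑dimethoxyphenyl)‑3,4‑dimethylcyclobutan‑1‑one, via keteniminium triflate 5 (not isolated), via cyclobutaniminium triflate 6 (not isolated)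
Conditions: Tf2O, 2,4,6‑collidine, excess 4 (condensed), ClCH2CH2Cl, sealed tube, −20 → 60 °C; then aq NaHCO3, CH2Cl2, rt
Reagents that add atoms: water, O
Why: Ghosez keteniminium–olefin [2+2] cycloaddition followed by iminium hydrolysis: the addition is suprafacial on the olefin, so the two methyl groups stay cis, and the C2‑symmetric auxiliary (one methyl projecting into the half‑space through which the olefin approaches the central carbon anti to the aryl group) should select one of the two enantiotopic orientations of cis‑2‑butene and so set C3/C4 as (3R,4S); C2 forms as an epimer mixture that is of no consequence.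

**Step 3**
Reactants: 8 5‑bromo‑2‑methoxyphenol
Product: 9 2‑(benzyloxy)‑4‑bromo‑1‑methoxybenzene
Conditions: BnBr, K2CO3, DMF, rt
Reagents that add atoms: benzyl bromide, BrCc1ccccc1
Why: Williamson ether synthesis on a phenoxide; the benzyl group is chosen because it can be removed at the end without acid or base.

**Step 4**
Reactants: 9 2‑(benzyloxy)‑4‑bromo‑1‑methoxybenzene; 7 (3R,4S)‑2‑(3,4‑dimethoxyphenyl)‑3,4‑dimethylcyclobutan‑1‑one
Product: 12 (3R,4S)‑1‑[3‑(benzyloxy)‑4‑methoxyphenyl]‑2‑(3,4‑dimethoxyphenyl)‑3,4‑dimethylcyclobutan‑1‑ol, via aryllithium 10 (not isolated), via arylcerium dichloride 11 (not isolated)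
Conditions: n‑BuLi, THF, −78 °C; anhydrous CeCl3, −78 °C; then 7, −78 °C; aq NH4Cl
Reagents that add atoms: none
Why: bromine–lithium exchange, transmetalation to the weakly basic organocerium and 1,2‑addition to the strained ketone; the low basicity should suppress enolisation so that the cis‑dimethyl centres are kept, and the new carbinol centre (like C2) need not be controlled because both are erased in step 5.

**Step 5**
Reactants: 12 (3R,4S)‑1‑[3‑(benzyloxy)‑4‑methoxyphenyl]‑2‑(3,4‑dimethoxyphenyl)‑3,4‑dimethylcyclobutan‑1‑ol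
Product: 13 (2S,3S,4R)‑7‑(benzyloxy)‑4‑(3,4‑dimethoxyphenyl)‑6‑methoxy‑2,3‑dimethyl‑3,4‑dihydronaphthalen‑1(2H)‑one
Conditions: AgNO3 (20 mol %), K2S2O8 (2.5 equiv), CH2Cl2/H2O (1:1), 25 °C, vigorous stirring
Reagents that add atoms: none
Why: Ag(II), formed from Ag(I) and persulfate, oxidises the tertiary cyclobutanol (at O–H or through the radical cation of either electron‑rich arene) to the cyclobutyloxy radical, whose strain‑driven β‑scission breaks the bond between the carbinol carbon and the ArCH carbon, unveiling the aryl ketone and a 3,4‑dimethoxybenzylic radical; this radical (or the benzylic cation after one more electron transfer) attacks the arene carbon ortho to the new carbonyl, and loss of an electron and a proton restores the arene. The closest known reaction type is the silver/persulfate oxidative ring expansion of 1‑arylcyclobutanols to 1‑tetralones. The six‑membered ring closes by ortho attack of C4 on C4a (homolytic aromatic substitution), the four cyclobutane carbons becoming C1–C4 and the arene supplying C8a and C4a. C4 is the only new stereocentre: it arises from a planar benzylic intermediate, so all carbinol/C2 epimers of 12 converge, and the aryl group should take the position trans to the adjacent C3 methyl in a chair‑like transition state (1,2‑induction), while C2 and C3 are not touched and keep their cis relationship in the non‑enolising medium. Three selectivities are needed: scission toward the benzylic and not the methyl‑bearing carbon (secured by the radical‑stabilising dimethoxyphenyl group), closure para and not ortho to the benzyloxy group (the ortho site is flanked by OBn and the acyl group), and no further oxidation of the product (its fused ring is deactivated by the ketone that the step creates).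

**Step 6**
Reactants: 13 (2S,3S,4R)‑7‑(benzyloxy)‑4‑(3,4‑dimethoxyphenyl)‑6‑methoxy‑2,3‑dimethyl‑3,4‑dihydronaphthalen‑1(2H)‑one
Product: 14 schisandrone, (2S,3S,4R)‑4‑(3,4‑dimethoxyphenyl)‑7‑hydroxy‑6‑methoxy‑2,3‑dimethyl‑3,4‑dihydronaphthalen‑1(2H)‑one
Conditions: H2 (1 atm), 10 % Pd/C, EtOAc, rt
Reagents that add atoms: none
Why: hydrogenolysis of an aryl benzyl ether under neutral conditions; no acid or base is present, so the epimerisable C2 centre and the other stereocentres should stay as set.

**Compound list**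
1 | (3,4‑dimethoxyphenyl)acetyl chloride | COc1ccc(CC(Cl)=O)cc1OC | starting material
2 | (2R,5R)‑2,5‑dimethylpyrrolidine | C[C@@H]1CC[C@@H](C)N1 | starting material
3 | 2‑(3,4‑dimethoxyphenyl)‑1‑[(2R,5R)‑2,5‑dimethylpyrrolidin‑1‑yl]ethan‑1‑one | COc1ccc(CC(=O)N2[C@H](C)CC[C@H]2C)cc1OC | intermediate
4 | (Z)‑but‑2‑ene | C/C=C\C | starting material
5 | (2R,5R)‑1‑[2‑(3,4‑dimethoxyphenyl)ethenylidene]‑2,5‑dimethylpyrrolidin‑1‑ium triflate | COc1ccc(C=C=[N+]2[C@H](C)CC[C@H]2C)cc1OC.[O-]S(=O)(=O)C(F)(F)F | intermediate (not isolated)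
6 | (2R,5R)‑1‑[(3R,4S)‑2‑(3,4‑dimethoxyphenyl)‑3,4‑dimethylcyclobutylidene]‑2,5‑dimethylpyrrolidin‑1‑ium triflate (C2 epimers) | C[C@@H]1CC[C@@H](C)[N+]1=C2C(c3ccc(OC)c(OC)c3)[C@H](C)[C@@H]2C.[O-]S(=O)(=O)C(F)(F)F | intermediate (not isolated)
7 | (3R,4S)‑2‑(3,4‑dimethoxyphenyl)‑3,4‑dimethylcyclobutan‑1‑one (cis‑3,4‑dimethyl; C2 epimers) | O=C1C(c2ccc(OC)c(OC)c2)[C@H](C)[C@@H]1C | intermediate
8 | 5‑bromo‑2‑methoxyphenol | COc1ccc(Br)cc1O | starting material
9 | 2‑(benzyloxy)‑4‑bromo‑1‑methoxybenzene | COc1ccc(Br)cc1OCc1ccccc1 | intermediate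
10 | [3‑(benzyloxy)‑4‑methoxyphenyl]lithium | COc1ccc([Li])cc1OCc1ccccc1 | intermediate (not isolated)
11 | [3‑(benzyloxy)‑4‑methoxyphenyl]cerium dichloride | COc1ccc([Ce](Cl)Cl)cc1OCc1ccccc1 | intermediate (not isolated)
12 | (3R,4S)‑1‑[3‑(benzyloxy)‑4‑methoxyphenyl]‑2‑(3,4‑dimethoxyphenyl)‑3,4‑dimethylcyclobutan‑1‑ol (cis‑3,4‑dimethyl; C1/C2 epimers) | OC1(c2ccc(OC)c(OCc3ccccc3)c2)C(c2ccc(OC)c(OC)c2)[C@H](C)[C@@H]1C | intermediate
13 | (2S,3S,4R)‑7‑(benzyloxy)‑4‑(3,4‑dimethoxyphenyl)‑6‑methoxy‑2,3‑dimethyl‑3,4‑dihydronaphthalen‑1(2H)‑one | COc1cc2c(cc1OCc1ccccc1)C(=O)[C@@H](C)[C@@H](C)[C@@H]2c1ccc(OC)c(OC)c1 | intermediate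
14 | schisandrone, (2S,3S,4R)‑4‑(3,4‑dimethoxyphenyl)‑7‑hydroxy‑6‑methoxy‑2,3‑dimethyl‑3,4‑dihydronaphthalen‑1(2H)‑one | COc1cc2c(cc1O)C(=O)[C@@H](C)[C@@H](C)[C@@H]2c1ccc(OC)c(OC)c1 | target

**Total step count:** 6
**Longest linear sequence:** 5 steps (1, 2, 4, 5, 6)

**Steps most likely to fail**

Step 5 (key step). The electron‑rich benzylic radical may be oxidised further before it closes on the arene. The cation would then be intercepted by the carbonyl oxygen and drain into a dihydrofuran or furan, or C2 would epimerise on this detour. Closure ortho to the benzyloxy group and over‑oxidation of the two dialkoxyarenes are smaller risks. The fallback closes the ring at a metal instead of at a free radical or cation and sets out from cyclobutanone 7. Commercial 4‑bromo‑2‑methoxyphenol would be benzylated (BnBr, K2CO3, DMF) to 1‑(benzyloxy)‑4‑bromo‑2‑methoxybenzene F1 and iodinated para to the methoxy group (NIS, cat. TFA, MeCN) to 1‑(benzyloxy)‑4‑bromo‑5‑iodo‑2‑methoxybenzene F2. Selective iodine–magnesium exchange (i‑PrMgCl·LiCl, THF, −40 °C) should give [5‑(benzyloxy)‑2‑bromo‑4‑methoxyphenyl]magnesium chloride F3, which is added to 7 (LaCl3·2LiCl, THF, −40 → 0 °C) to give the ortho‑bromo cyclobutanol (3R,4S)‑1‑[5‑(benzyloxy)‑2‑bromo‑4‑methoxyphenyl]‑2‑(3,4‑dimethoxyphenyl)‑3,4‑dimethylcyclobutan‑1‑ol F4. Under nickel/photoredox dual catalysis (Ir photocatalyst, NiBr2·glyme/dtbbpy, 2,4,6‑collidine, blue light, rt) the alkoxy radical formed by proton‑coupled electron transfer opens the ring as before. The benzylic radical is captured by the aryl–nickel species generated from the ortho C–Br bond, and reductive elimination forms the C4–C4a bond, which rejoins the route at 13. The intermolecular ring‑opening arylation of tertiary cyclobutanols with aryl bromides under these conditions is known; its intramolecular use is redox‑neutral and avoids the benzylic cation.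

Step 2. The auxiliary may discriminate poorly between the two enantiotopic orientations of the small, symmetric olefin. The keteniminium ion may also be consumed by Friedel–Crafts attack on the electron‑rich arene of a second molecule. The fallback gives up auxiliary control and sets out from acid chloride 1 and olefin 4. Dehydrochlorination (Et3N) gives (3,4‑dimethoxyphenyl)ketene F5 in the flask, and Lewis acid‑promoted ketene–alkene [2+2] cycloaddition (EtAlCl2, CH2Cl2, −78 °C) should give the racemic cis‑3,4‑dimethyl cyclobutanone rac‑(3R*,4S*)‑2‑(3,4‑dimethoxyphenyl)‑3,4‑dimethylcyclobutan‑1‑one F6. Steps 4 and 5, run unchanged on the racemate, give the racemic cyclobutanol F7 and the racemic O‑benzyl tetralone F8. The enantiomers of F8 are separated by preparative SFC on a chiral stationary phase, and the (2S,3S,4R)‑enantiomer is 13, where the route is rejoined.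

Step 4. The aryl metal may act as a base toward the α‑aryl cyclobutanone. Enolisation on the aryl‑bearing side only returns ketone, but enolisation on the methyl‑bearing side would erode the cis‑dimethyl relationship. The fallback changes the nucleophile class and sets out from aryllithium 10. Transmetalation with ClTi(OiPr)3 (THF, −78 → 0 °C) gives [3‑(benzyloxy)‑4‑methoxyphenyl]titanium triisopropoxide F9, an essentially non‑basic σ‑aryl donor that should still add to the strained ketone 7 (0 °C → rt). The route is rejoined at 12.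

**Further compounds**
F1 | step 5 | 1‑(benzyloxy)‑4‑bromo‑2‑methoxybenzene | COc1cc(Br)ccc1OCc1ccccc1
F2 | step 5 | 1‑(benzyloxy)‑4‑bromo‑5‑iodo‑2‑methoxybenzene | COc1cc(Br)c(I)cc1OCc1ccccc1
F3 | step 5 | [5‑(benzyloxy)‑2‑bromo‑4‑methoxyphenyl]magnesium chloride | COc1cc(Br)c([Mg]Cl)cc1OCc1ccccc1
F4 | step 5 | (3R,4S)‑1‑[5‑(benzyloxy)‑2‑bromo‑4‑methoxyphenyl]‑2‑(3,4‑dimethoxyphenyl)‑3,4‑dimethylcyclobutan‑1‑ol (C1/C2 epimers) | OC1(c2cc(OCc3ccccc3)c(OC)cc2Br)C(c2ccc(OC)c(OC)c2)[C@H](C)[C@@H]1C
F5 | step 2 | (3,4‑dimethoxyphenyl)ketene | COc1ccc(C=C=O)cc1OC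
F6 | step 2 | rac‑(3R*,4S*)‑2‑(3,4‑dimethoxyphenyl)‑3,4‑dimethylcyclobutan‑1‑one (racemate, C2 epimers) | O=C1C(c2ccc(OC)c(OC)c2)[C@H](C)[C@@H]1C.O=C1C(c2ccc(OC)c(OC)c2)[C@@H](C)[C@H]1C
F7 | step 2 | rac‑(3R*,4S*)‑1‑[3‑(benzyloxy)‑4‑methoxyphenyl]‑2‑(3,4‑dimethoxyphenyl)‑3,4‑dimethylcyclobutan‑1‑ol (racemate, C1/C2 epimers) | OC1(c2ccc(OC)c(OCc3ccccc3)c2)C(c2ccc(OC)c(OC)c2)[C@H](C)[C@@H]1C.OC1(c2ccc(OC)c(OCc3ccccc3)c2)C(c2ccc(OC)c(OC)c2)[C@@H](C)[C@H]1C
F8 | step 2 | rac‑(2S*,3S*,4R*)‑7‑(benzyloxy)‑4‑(3,4‑dimethoxyphenyl)‑6‑methoxy‑2,3‑dimethyl‑3,4‑dihydronaphthalen‑1(2H)‑one (racemate) | COc1cc2c(cc1OCc1ccccc1)C(=O)[C@@H](C)[C@@H](C)[C@@H]2c1ccc(OC)c(OC)c1.COc1cc2c(cc1OCc1ccccc1)C(=O)[C@H](C)[C@H](C)[C@H]2c1ccc(OC)c(OC)c1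
F9 | step 4 | [3‑(benzyloxy)‑4‑methoxyphenyl]titanium triisopropoxide | COc1ccc([Ti](OC(C)C)(OC(C)C)OC(C)C)cc1OCc1ccccc1
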